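Read at 90.0 s, the last reading of both earlier runs, the winter flask holds 13.8% product and the autumn flask 30.3%. Product thus grows 2.20-fold for 2.25-fold salt, which reads as an order of 0.970 in salt.

| setting | winter | autumn | flask |
|---|---|---|---|
| substrate | 49 mM | 49 mM | 49 mM |
| salt in the second phase | 2 equiv | 4.5 equiv | 3.00 equiv |
| spent carrier | 15 mol% | 15 mol% | 15 mol% |
| added ligand | 3.7 mM | 3.7 mM | 3.7 mM |
| remark | run made earlier | run made earlier |  |
| volume of the second phase over the first |  |  | 2.0 |

| run | time / s | product / % | substrate / % |
|---|---|---|---|
| winter | 10.0 | 0.6 | 98.9 |
| winter | 12.0 | 0.2 | 99.7 |
| winter | 20.0 | 2.1 | 99.1 |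
| winter | 30.0 | 5.0 | 97.4 |
| winter | 50.0 | 9.7 | 91.9 |
| winter | 90.0 | 13.8 | 85.3 |
| autumn | 10.0 | 2.5 | 96.9 |
| autumn | 20.0 | 6.6 | 93.6 |
| autumn | 30.0 | 10.7 | 90.0 |
| autumn | 50.0 | 17.4 | 83.4 |
| autumn | 60.0 | 18.9 | 79.1 |
| autumn | 90.0 | 30.3 | 72.3 |

(scatter of a reading: 1 percentage point)

- in the second phase: salt in the second phase, spent salt in the second phase; everything else is in the first
- charges count per volume of the first phase; a concentration in a rate is the amount of a species over the volume of its own phase; every rate counts per litre of the first phase
- the numbers in the tables scatter with a standard deviation of 1 percentage point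
- steps thought possible: added ligand + fresh carrier <-> idle complex; spent carrier + salt in the second phase <-> fresh carrier + spent salt in the second phase; substrate + fresh carrier -> product + spent carrier
- the earlier runs hold the two phases in the same ratio of volumes as the flask asked about
- no earlier run changes the charge of spent carrier; that part of a forecast is a guess

* apparent order in salt in the second phase when 30% of the substrate are converted (percent change of the rate of making product for one percent more salt in the second phase charged)
* apparent order in spent carrier when 30% of the substrate are converted (percent change of the rate of making product for one percent more spent carrier charged)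

One number carries this: the turnover rate per equivalent, meaning product made per carrier charged, per equivalent of salt charged, per unit time. It reads 0.299 min⁻¹ in the autumn run and 0.307 min⁻¹ in the winter run.

For the flask at 3.00 equiv it gives a ladder. One round of the carrier takes 1.11 min, and the lag seen in the winter run, about 10.0 s, is shorter than that round. The time to 30% is 2.23 min, longer than that round. At this same rate the salt charged lasts 22.3 min, longer than the time to 30%. By 30% the carrier has gone round 2.00 times and the flask has used 10.0% of its salt, against 6.73% in the autumn run at its reading. Putting that mean salt back in and going round once more gives 2.27 min.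

A rate that follows salt one to one points to the exchange of spent carrier with salt as rate-limiting step, and that step takes spent carrier one to one as well. This reckoning therefore commits to about 1 for both orders, the carrier part being a guess.

The forecast says 1.2 for salt and 1.6 for spent carrier, holding of the carrier that “the order nears 2 if binding is tight”.

The flask gives 1.0 and 1.1, and reaches 30% at 2.25 min.

    added ligand + fresh carrier ⇌ idle complex (K = 20000 L mol⁻¹, k = 4.00 L mol⁻¹ s⁻¹)
    spent carrier + salt in the second phase ⇌ fresh carrier + spent salt in the second phase (K = 0.230, k = 0.290 L mol⁻¹ s⁻¹)
    substrate + fresh carrier → product + spent carrier (k = 4.30 L mol⁻¹ s⁻¹)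

At 1.12 min in the flask, spent carrier has a half-life of 0.58 min by the forward exchange alone, while fresh carrier, by its reaction with substrate as charged, has 0.0548 min, ten times shorter. At 2.25 min the catalyst stands at 77.3% spent carrier, 8.69% fresh carrier and 14.0% idle complex. Carried to a flask with twice the spent carrier, 0.299 min⁻¹ gives a time factor of 0.500 to 30%, and that run gives 0.502.

The readings stem from a simulated flask for substances that don't exist.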